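The earlier runs and the new flask are simulated for substances that don't exist; scatter was added.

A flat curve invites the conclusion that the flask has nothing left to react, so we ask first what the flat stretch of the summer run actually holds.

- summer: left-handed substrate 12 mM; right-handed substrate 12 mM; reagent 12 mM; free catalyst 24 µM; the very flask that is asked about, followed so far
- flask: left-handed substrate 12 mM; reagent 12.0 mM; free catalyst 24 µM; right-handed substrate 12 mM; time 8.0 d

- summer (time / d: left-handed substrate / %, right-handed substrate / %): 0.250: 21.8, 49.5; 0.833: 14.6, 49.9; 1.25: 11.8, 47.9; 2.00: 8.7, 49.7; 3.00: 8.9, 50.7; 4.00: 8.6, 48.9

(readings scatter by 1 percentage point)

- free catalyst is single-handed; left-handed substrate and right-handed substrate are mirror images of each other, charged as a racemate, each of them at the stated concentration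
- steps thought possible: reagent + free catalyst + left-handed substrate -> free catalyst + left-handed product; reagent + free catalyst + right-handed substrate -> free catalyst + right-handed product; 2 free catalyst -> spent catalyst A; free catalyst -> spent catalyst B
- an excess is the difference of the two amounts in percent of their sum
- an excess is below zero if the other one leads

- part of the left-handed substrate and right-handed substrate charged together that has reacted at 8.0 d
- excess of left-handed product over right-handed product in the product at 8.0 d
- excess of right-handed substrate over left-handed substrate among what is left of the two at 8.0 d

The flask asked about is the summer run followed further. Percentages of substrate are of the two substrates charged together.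

1. The level. From 2.00 d on, the left-handed substrate reads 8.73 % on average. The right-handed substrate averages 49.4 %. So from a share of 0.5 of the two substrates charged together for each, the right-handed substrate has lost 0.567 %, far less than the 41.3 % lost by the left-handed substrate.

2. The rule. In this flask reagent and left-handed substrate are charged equal, and they fall together because the right-handed side takes so little. The rate goes as free catalyst times the square of left-handed substrate, so the pace at which the reciprocal of that substrate, taken as a fraction, climbs follows free catalyst, and the climb itself follows free catalyst summed over time. The whole climb from charge to stall is the catalyst budget 9.45. The level stands above zero, which points to catalyst deactivation, not to an empty charge.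

3. The curve. The first reading gives a pace of 10.3 d⁻¹, which would reach the budget in 0.917 d. Yet at 0.833 d the climb is 4.85, about half of the budget. That slowing is the knee. At 2.00 d the climb reads 9.49, and the curve is level.

4. Our reckoning. We hold both readings to 8.0 d, which gives 41.8 % reacted, eS 70.0 % and eP 97.3 %. The last rests on a loss read with a scatter of 1 percentage point per reading.

Its ground being that “The left-handed substrate falls fast and then nearly stalls”, the forecast gives 43.3 %, 97.2 % and 74.3 %, higher on c than our figure.

The flask gives 42.6 %, 95.3 % and 70.9 %. At 8.00 d it holds 8.35 % left-handed substrate and 15 % of the reagent's own charge, beside 0.361 % free catalyst. That substrate level means a climb of 9.98, against our budget of 9.45.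

    reagent + free catalyst + left-handed substrate → free catalyst + left-handed product (k = 8.09 × 10⁵ M⁻² h⁻¹)
    reagent + free catalyst + right-handed substrate → free catalyst + right-handed product (k = 9090 M⁻² h⁻¹)
    2 free catalyst → spent catalyst A (k = 1060 M⁻¹ h⁻¹)
    free catalyst → spent catalyst B (k = 0.0233 h⁻¹)

The neighbour with 4.8 mM of reagent shows the same 0.361 % free catalyst. Counted in the two substrates charged together, its reagent starts 30.0 % below the left-handed substrate, so the logarithm of their ratio climbs by that gap times the budget. This gives 30.7 % left-handed substrate and eS 23.9 %. The neighbour gives 30.8 % and 23.6 %.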